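**Plan**
- Retrosynthetic cuts: the C4–O aroyl bond; the C8–CH3 bond and the C7=C8 unsaturation (back to a C9 ketone); the C1–C5 bond of the five-membered ring; then C4–isopropyl, and C5=C6 and C1–C2 of a decalin (Robinson annulation).
- Enabling feature: C5 sits between the oxygen-bearing C6 and the quaternary C1. The C1–C5 bond can therefore come from the C1–C6 bond of a cis-decalin that carries a leaving group on C5 and a hydroxyl on C6. One 1,2-shift of C1 contracts ring A (C1–C6) to the cyclopentane and enlarges ring B to the cycloheptanone.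
- Forward order: ring B is the cyclohexanone 1; ring A is annulated with methyl vinyl ketone; isopropyl addition, dihydroxylation and mesylation arm the decalin; the shift gives the 5-7 skeleton; C6 is then reduced, O4 aroylated, and the C9 ketone turned into the 8-methyl enone.
- Stereochemistry: C1 from the (R)-1-phenylethylamine imine; C4 by axial organocerium attack anti to the angular methyl; the C5 and C6 oxygens by hydroxyl-directed osmylation; C5 of the target by inversion in the shift (trans fusion); C6 by thermodynamically controlled reduction.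

Key step: step 6

Remark on numbering: atom numbers are those of the daucane skeleton of the target (C1 quaternary methyl carbon, C2, C3, C4 isopropyl carbinol, C5 ring-fusion CH, C6 carbinol, C7=C8, C9 ketone, C10); β is the face of the C1 methyl group, α the opposite face.
Assumption: the (R)-amine is taken to give the (R)-quaternary centre, the mirror-image sense of the usual result with the (S)-amine; the dioxolane only changes the CIP priorities, not the facial course.

**Step 1**
Reactants: 1 7-methyl-1,4-dioxaspiro[4.5]decan-8-one (racemic); 2 (R)-1-phenylethylamine; 3 methyl vinyl ketone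
Product: 6 (R)-7-methyl-7-(3-oxobutyl)-1,4-dioxaspiro[4.5]decan-8-one, via ketimine 4 (not isolated), via Michael-adduct ketimine 5 (not isolated)
Conditions: 2, TsOH (cat.), toluene, reflux, azeotropic removal of water; then 3, THF, 23 °C; then 20% aq. AcOH, 23 °C
Reagents that add atoms: water, O
Why: Chiral-imine Michael addition (asymmetric first stage of a Robinson annulation), in which the imine reacts through its more substituted secondary enamine tautomer in a cyclic aza-ene-like transition state, the phenyl group of the auxiliary screens one face so that the vinyl ketone adds to the other and sets the quaternary C1 as R, and mild aqueous acid then hydrolyses the imine without opening the dioxolane.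

**Step 2**
Reactants: 6 (R)-7-methyl-7-(3-oxobutyl)-1,4-dioxaspiro[4.5]decan-8-one
Product: 7 (R)-4a-methyl-6,6-(ethylenedioxy)-4,4a,5,6,7,8-hexahydronaphthalen-2(3H)-one (C4 ketone; C5=C6; C9 dioxolane)
Conditions: NaOMe, MeOH, 23 → 60 °C
Reagents that add atoms: none
Why: Intramolecular aldol condensation (second stage of the Robinson annulation), in which the methyl ketone enolate closes ring A on the ring ketone and dehydration gives the conjugated enone, while the quaternary C1 cannot epimerise and the ketal is inert to base.

**Step 3**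
Reactants: 7 (R)-enone; 8 isopropylmagnesium chloride
Product: 9 (2R,4aR)-4a-methyl-2-(propan-2-yl)-6,6-(ethylenedioxy)-2,3,4,4a,5,6,7,8-octahydronaphthalen-2-ol (tertiary allylic alcohol; C4–OH β; isopropyl α)
Conditions: CeCl3 (anhydrous), THF, −78 °C; then H2O
Reagents that add atoms: none
Why: 1,2-Addition of an organocerium reagent to an enone, in which the weakly basic cerium reagent suppresses enolisation, reduction and conjugate addition, and the isopropyl group should enter axially on the face opposite the axial angular methyl (the stereoelectronically preferred course for cyclohexenones of this type), so that the new C4 hydroxyl ends up β, cis to the C1 methyl.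

**Step 4**
Reactants: 9 tertiary allylic alcohol
Product: 11 cis-fused 4α-isopropyl-1β-methyl-9,9-(ethylenedioxy)decalin-4β,5β,6β-triol, via TMEDA-ligated osmate ester 10 (not isolated)
Conditions: OsO4 (1.05 equiv), TMEDA, CH2Cl2, −78 °C; then aq. Na2SO3, THF, 60 °C
Reagents that add atoms: osmium tetroxide, O=[Os](=O)(=O)=O
Why: Hydrogen-bond-directed dihydroxylation with the OsO4·TMEDA complex, in which the C4 hydroxyl binds an oxo ligand and delivers the reagent to the β face of C5=C6; that face is open in the half-chair where the bulky isopropyl group is pseudoequatorial, the C4 hydroxyl pseudoaxial and the C1 methyl pseudoequatorial, so both new C–O bonds at C5 and C6 are cis to the C4 oxygen and the ring fusion becomes cis.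

**Step 5**
Reactants: 11 triol
Product: 12 cis-fused 4β,6β-dihydroxy-4α-isopropyl-1β-methyl-9,9-(ethylenedioxy)decalin-5β-yl methanesulfonate
Conditions: MsCl, Et3N, CH2Cl2, −20 → 0 °C
Reagents that add atoms: methanesulfonyl chloride, CS(=O)(=O)Cl
Why: Sulfonylation (sulfene pathway) of the only secondary hydroxyl; the two tertiary hydroxyls do not react under these conditions and, being cis to the mesylate, cannot displace it to form an epoxide.

**Step 6**
Reactants: 12 diol mesylate
Product: 14 trans-fused (5α-H) 4β-hydroxy-4α-isopropyl-1β-methyl-9,9-(ethylenedioxy)hydroazulen-6-one, via chloroaluminium diolate 13 (not isolated)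
Conditions: Et2AlCl (3 equiv), CH2Cl2, −78 → −20 °C; then aq. potassium sodium tartrate
Reagents that add atoms: none
Why: Et2AlCl first ties the two 1,3-diaxial tertiary hydroxyls into the cyclic chloroaluminium diolate 13, which locks ring A in the chair with the isopropyl group and the C5 mesylate equatorial, so that the C6–C1 bond is antiperiplanar to C5–OMs; further Et2AlCl then pulls on the mesylate while the C6 oxygen pushes, C1 moves from C6 to C5 and C6 becomes the ketone, an organoaluminium-promoted pinacol-type (semipinacol) rearrangement of a 2-mesyloxy alcohol whose closest precedent is the conversion of decalin-1,2-diol monosulfonates into hydroazulenones. No ring is closed by cyclisation: the single 1,2-shift contracts ring A to the cyclopentane by forming C1–C5 and at the same time enlarges ring B to the cycloheptanone. The only stereocentre made is C5, and it is set by the stereospecific course of the shift (inversion at C5 because C1 arrives anti to the leaving group, retention at C1), so the all-cis arrangement of the C4, C5 and C6 oxygens on the methyl face is translated into the trans ring fusion with the C4 oxygen cis to the C1 methyl. The selectivity needed is migration of the C6–C1 bond and not of the equally antiperiplanar C4–C3 bond, and it rests on the fully substituted C1 being a far better migrating carbon than the C3 methylene and on the relief of strain in the crowded C1–C6 bond. The cis-related oxygens cannot reach the back of C5, so no epoxide can form, and the Lewis-acidic, non-basic medium avoids the retro-aldol opening that a potassium alkoxide of the β-hydroxy ketone would invite.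

**Step 7**
Reactants: 14 β-hydroxy ketone
Product: 15 trans-fused 4α-isopropyl-1β-methyl-9,9-(ethylenedioxy)hydroazulene-4β,6α-diol
Conditions: Li, NH3(l), THF, t-BuOH, −78 °C; then NH4Cl
Reagents that add atoms: none
Why: Dissolving-metal reduction of a ketone, chosen because a hydride would attack C6 anti to the pseudoaxial C1 methyl and give the 6β-alcohol, whereas electron transfer passes through a configurationally mobile carbinyl anion and should give the more stable pseudoequatorial 6α-alkoxide, which is also held by chelation to the C4 oxygen.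

**Step 8**
Reactants: 15 diol
Product: 16 6α-(triisopropylsilyloxy)-4α-isopropyl-1β-methyl-9,9-(ethylenedioxy)hydroazulen-4β-ol
Conditions: TIPSOTf, 2,6-lutidine, CH2Cl2, 0 °C
Reagents that add atoms: triisopropylsilyl trifluoromethanesulfonate, CC(C)[Si](C(C)C)(C(C)C)OS(=O)(=O)C(F)(F)F
Why: Silylation with a silyl triflate and a hindered pyridine base, in which only the secondary C6 hydroxyl reacts because the tertiary C4 hydroxyl is too hindered for the bulky silyl group.

**Step 9**
Reactants: 17 4-hydroxybenzoic acid
Product: 19 4-(triisopropylsilyloxy)benzoic acid, via silyl ester 18 (not isolated)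
Conditions: TIPSCl (2.2 equiv), imidazole, DMF, 23 °C; then AcOH, THF/H2O, 23 °C
Reagents that add atoms: triisopropylsilyl chloride, CC(C)[Si](Cl)(C(C)C)C(C)C
Why: Silylation of both acidic OH groups followed by selective hydrolysis of the labile silyl ester, which leaves the acid-stable aryl silyl ether.

**Step 10**
Reactants: 19 4-(triisopropylsilyloxy)benzoic acid
Product: 20 4-(triisopropylsilyloxy)benzoyl chloride
Conditions: (COCl)2, DMF (cat.), CH2Cl2, 0 → 23 °C
Reagents that add atoms: oxalyl chloride, ClC(=O)C(Cl)=O
Why: Acid chloride formation through Vilsmeier-type activation by oxalyl chloride and catalytic DMF, conditions the aryl silyl ether tolerates.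

**Step 11**
Reactants: 16 tertiary alcohol; 20 4-(triisopropylsilyloxy)benzoyl chloride
Product: 22 6α-(triisopropylsilyloxy)-4α-isopropyl-1β-methyl-9,9-(ethylenedioxy)hydroazulen-4β-yl 4-(triisopropylsilyloxy)benzoate, via lithium alkoxide 21 (not isolated)
Conditions: LiN(SiMe3)2, THF, −78 °C; then 20, −78 → 0 °C
Reagents that add atoms: none
Why: Acylation of a preformed lithium tertiary alkoxide with an acid chloride, the established way to esterify hindered tertiary alcohols; the bulky silyl group on O6 resists 1,5-migration to the neighbouring alkoxide and no enolisable carbonyl is present.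

**Step 12**
Reactants: 22 ketal ester
Product: 23 6α-(triisopropylsilyloxy)-4α-isopropyl-1β-methyl-9-oxohydroazulen-4β-yl 4-(triisopropylsilyloxy)benzoate
Conditions: PPTS, acetone/H2O, 55 °C
Reagents that add atoms: water, O
Why: Acid-catalysed hydrolysis of the dioxolane under buffered conditions that spare both silyl ethers and the tertiary ester.

**Step 13**
Reactants: 23 C9 ketone
Product: 24 7,8-didehydro enone (C7=C8–C9=O) of 23
Conditions: IBX, DMSO/fluorobenzene, 65 °C
Reagents that add atoms: none
Why: IBX dehydrogenation of a ketone to the enone, which can only run towards C8–C7 because the other α-carbon, C10, is attached to the quaternary C1 and has no β-hydrogen.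

**Step 14**
Reactants: 24 enone
Product: 25 8-iodo enone
Conditions: I2, pyridine, CH2Cl2, 0 → 23 °C
Reagents that add atoms: iodine, II
Why: α-Iodination of an enone with iodine and pyridine (conjugate addition of pyridine, iodination of the enolate, elimination), which places iodine only on C8.

**Step 15**
Reactants: 25 8-iodo enone
Product: 26 8-methyl enone (bis-silyl ether of the target)
Conditions: Me4Sn, Pd2(dba)3 (cat.), AsPh3, CuI (cat.), NMP, 80 °C
Reagents that add atoms: tetramethylstannane, C[Sn](C)(C)C
Why: Stille cross-coupling of a 2-iodoenone with tetramethyltin under copper-assisted, base-free conditions that leave the ester, the silyl ethers and the enone untouched.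

**Step 16**
Reactants: 26 bis-silyl ether
Product: 27 (3R,3aS,4S,8aR)-4-hydroxy-6,8a-dimethyl-7-oxo-3-(propan-2-yl)-1,2,3,3a,4,7,8,8a-octahydroazulen-3-yl 4-hydroxybenzoate (target)
Conditions: HF·pyridine, pyridine, THF, 0 → 23 °C
Reagents that add atoms: none
Why: Fluoride-induced cleavage of the aryl and the secondary silyl ether under mildly acidic conditions, which avoids base-induced acyl migration from O4 to the neighbouring O6.

**Compound list**
1 | 7-methyl-1,4-dioxaspiro[4.5]decan-8-one (racemic) | CC1CC2(CCC1=O)OCCO2 | starting material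
2 | (R)-1-phenylethylamine | C[C@@H](N)c1ccccc1 | starting material
3 | methyl vinyl ketone | CC(=O)C=C | starting material
4 | N-[(R)-1-phenylethyl] ketimine of 1 | CC1CC2(OCCO2)CCC1=N[C@H](C)c1ccccc1 | intermediate (not isolated)
5 | N-[(R)-1-phenylethyl] ketimine of 6 | CC(=O)CC[C@]1(C)CC2(OCCO2)CCC1=N[C@H](C)c1ccccc1 | intermediate (not isolated)
6 | (R)-7-methyl-7-(3-oxobutyl)-1,4-dioxaspiro[4.5]decan-8-one | CC(=O)CC[C@]1(C)CC2(OCCO2)CCC1=O | intermediate
7 | (R)-4a-methyl-6,6-(ethylenedioxy)-4,4a,5,6,7,8-hexahydronaphthalen-2(3H)-one | C1CC2(OCCO2)C[C@@]3(C)CCC(=O)C=C13 | intermediate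
8 | isopropylmagnesium chloride | CC(C)[Mg]Cl | starting material
9 | (2R,4aR)-4a-methyl-2-(propan-2-yl)-6,6-(ethylenedioxy)-2,3,4,4a,5,6,7,8-octahydronaphthalen-2-ol (C4–OH β) | C1CC2(OCCO2)C[C@@]3(C)CC[C@@](O)(C(C)C)C=C13 | intermediate
10 | TMEDA-ligated cyclic osmate ester (hexavalent osmium) across O5 and O6 of triol 11 | C1CC2(OCCO2)C[C@@]3(C)CC[C@@](O)(C(C)C)[C@@H]4O[Os-2]5(=O)(=O)(O[C@]134)[N+](C)(C)CC[N+]5(C)C | intermediate (not isolated)
11 | cis-fused 4α-isopropyl-1β-methyl-9,9-(ethylenedioxy)decalin-4β,5β,6β-triol | C1CC2(OCCO2)C[C@@]3(C)CC[C@@](O)(C(C)C)[C@H](O)[C@@]13O | intermediate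
12 | 5β-methanesulfonate of triol 11 (key-step precursor) | C1CC2(OCCO2)C[C@@]3(C)CC[C@@](O)(C(C)C)[C@H](OS(C)(=O)=O)[C@@]13O | intermediate
13 | cyclic chloroaluminium 4,6-diolate of 12 | C1CC2(OCCO2)C[C@@]3(C)CC[C@@]4(C(C)C)[C@H](OS(C)(=O)=O)[C@@]13O[Al](Cl)O4 | intermediate (not isolated)
14 | trans-fused (5α-H) 4β-hydroxy-4α-isopropyl-1β-methyl-9,9-(ethylenedioxy)hydroazulen-6-one (key-step product) | C1CC(=O)[C@@H]2[C@](C)(CC[C@@]2(O)C(C)C)CC13OCCO3 | intermediate
15 | trans-fused 4α-isopropyl-1β-methyl-9,9-(ethylenedioxy)hydroazulene-4β,6α-diol | C1C[C@H](O)[C@@H]2[C@](C)(CC[C@@]2(O)C(C)C)CC13OCCO3 | intermediate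
16 | 6α-O-triisopropylsilyl ether of diol 15 | C1C[C@H](O[Si](C(C)C)(C(C)C)C(C)C)[C@@H]2[C@](C)(CC[C@@]2(O)C(C)C)CC13OCCO3 | intermediate
17 | 4-hydroxybenzoic acid | OC(=O)c1ccc(O)cc1 | starting material
18 | triisopropylsilyl 4-(triisopropylsilyloxy)benzoate | CC(C)[Si](C(C)C)(C(C)C)OC(=O)c1ccc(O[Si](C(C)C)(C(C)C)C(C)C)cc1 | intermediate (not isolated)
19 | 4-(triisopropylsilyloxy)benzoic acid | OC(=O)c1ccc(O[Si](C(C)C)(C(C)C)C(C)C)cc1 | intermediate
20 | 4-(triisopropylsilyloxy)benzoyl chloride | ClC(=O)c1ccc(O[Si](C(C)C)(C(C)C)C(C)C)cc1 | intermediate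
21 | lithium C4 alkoxide of 16 | [Li+].C1C[C@H](O[Si](C(C)C)(C(C)C)C(C)C)[C@@H]2[C@](C)(CC[C@@]2([O-])C(C)C)CC13OCCO3 | intermediate (not isolated)
22 | C4 4-(triisopropylsilyloxy)benzoate of 16 | C1C[C@H](O[Si](C(C)C)(C(C)C)C(C)C)[C@@H]2[C@](C)(CC[C@@]2(OC(=O)c4ccc(O[Si](C(C)C)(C(C)C)C(C)C)cc4)C(C)C)CC13OCCO3 | intermediate
23 | C9 ketone from 22 | O=C1CC[C@H](O[Si](C(C)C)(C(C)C)C(C)C)[C@@H]2[C@](C)(CC[C@@]2(OC(=O)c3ccc(O[Si](C(C)C)(C(C)C)C(C)C)cc3)C(C)C)C1 | intermediate
24 | C7=C8 enone from 23 | O=C1C=C[C@H](O[Si](C(C)C)(C(C)C)C(C)C)[C@@H]2[C@](C)(CC[C@@]2(OC(=O)c3ccc(O[Si](C(C)C)(C(C)C)C(C)C)cc3)C(C)C)C1 | intermediate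
25 | 8-iodo enone | O=C1C(I)=C[C@H](O[Si](C(C)C)(C(C)C)C(C)C)[C@@H]2[C@](C)(CC[C@@]2(OC(=O)c3ccc(O[Si](C(C)C)(C(C)C)C(C)C)cc3)C(C)C)C1 | intermediate
26 | 8-methyl enone (bis-silyl ether of the target) | O=C1C(C)=C[C@H](O[Si](C(C)C)(C(C)C)C(C)C)[C@@H]2[C@](C)(CC[C@@]2(OC(=O)c3ccc(O[Si](C(C)C)(C(C)C)C(C)C)cc3)C(C)C)C1 | intermediate
27 | (3R,3aS,4S,8aR)-4-hydroxy-6,8a-dimethyl-7-oxo-3-(propan-2-yl)-1,2,3,3a,4,7,8,8a-octahydroazulen-3-yl 4-hydroxybenzoate | CC1=C[C@H](O)[C@@H]2[C@](C)(CC[C@@]2(OC(=O)c2ccc(O)cc2)C(C)C)CC1=O | target

**Step count and risks**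
Total: 16 steps. Longest linear sequence: 14 steps (steps 1–8 and 11–16, from ketone 1); steps 9 and 10 make the acid chloride.

Steps most likely to fail:

Step 6. The shift may take the wrong ring bond, since C4–C3 is as well aligned with the mesylate as C6–C1 and the aluminium alkoxide at C4 can push it. The Lewis acid may also open the dioxolane. The fallback sets out from 12 and comes back at 14; it takes the C4 oxygen out of play and removes the Lewis acid. The less hindered of the two tertiary hydroxyls of 12, the one on C4 (the C6 hydroxyl sits on a ring-fusion carbon next to the quaternary C1), would be capped with Et3SiOTf and 2,6-lutidine at −78 °C to give the C4 triethylsilyl ether of the mesylate F1. Treatment with KN(SiMe3)2 in THF from −78 to 0 °C would then generate the C6 alkoxide as the only donor and should give, by the same C1 shift, the C4 triethylsilyl ether of the hydroazulenone F2. HF·pyridine in THF would free 14.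

Step 3. Facial selectivity of the isopropyl addition may be poor, because a bulky nucleophile can also attack equatorially, on the face of the angular methyl, which would give the C4 epimer. The fallback sets out from 7 and comes back at 9. Weitz–Scheffer epoxidation of 7 (H2O2, NaOH, MeOH, 0 °C) should deliver oxygen on the methyl face, as conjugate additions to this octalone do, to give the 5β,6β-epoxy ketone F3. The organocerium reagent from iPrMgCl and CeCl3 then adds to C4 anti to the epoxide oxygen to give the 5β,6β-epoxy-4β-alcohol F4. The epoxide, having served as a removable control element, would be taken back to the alkene with WCl6/n-BuLi in THF to give 9.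

Step 7. Thermodynamic control in the reduction may be incomplete: protonation of the carbinyl anion from the open α face would leave the 6β-alcohol. The fallback sets out from 14 and comes back at 15. NaBH4 in MeOH at 0 °C should reduce 14 cleanly from the open face to the 6β-alcohol F5. A Mitsunobu reaction with 4-nitrobenzoic acid (PPh3, diisopropyl azodicarboxylate, toluene) would invert C6 to the 6α 4-nitrobenzoate F6, and K2CO3 in MeOH would release 15.

**Further compounds**
F1 | step 6 | C4 triethylsilyl ether of mesylate 12 | C1CC2(OCCO2)C[C@@]3(C)CC[C@@](O[Si](CC)(CC)CC)(C(C)C)[C@H](OS(C)(=O)=O)[C@@]13O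
F2 | step 6 | C4 triethylsilyl ether of hydroazulenone 14 | C1CC(=O)[C@@H]2[C@](C)(CC[C@@]2(O[Si](CC)(CC)CC)C(C)C)CC13OCCO3
F3 | step 3 | 5β,6β-epoxy ketone from enone 7 | C1CC2(OCCO2)C[C@@]3(C)CCC(=O)[C@@H]4O[C@]134
F4 | step 3 | 5β,6β-epoxy-4α-isopropyl-4β-alcohol | C1CC2(OCCO2)C[C@@]3(C)CC[C@@](O)(C(C)C)[C@@H]4O[C@]134
F5 | step 7 | 6β-epimer of diol 15 | C1C[C@@H](O)[C@@H]2[C@](C)(CC[C@@]2(O)C(C)C)CC13OCCO3
F6 | step 7 | 6α 4-nitrobenzoate of diol 15 | C1C[C@H](OC(=O)c4ccc(cc4)[N+](=O)[O-])[C@@H]2[C@](C)(CC[C@@]2(O)C(C)C)CC13OCCO3
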